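The cyclopentane carries three contiguous stereocentres: C(OH)CH3, the CH bonded to the methylene link, and the CH bearing isopropenyl. If that methylene (between the cyclopentane and the six-membered enolised triketone ring) is temporarily a ketone, the five-membered ring is a β-hydroxy ketone whose other β-carbon bears isopropenyl. One rhodium-catalysed operation therefore suffices: asymmetric 1,4-addition of isopropenyl to an aryl enone, then aldol capture of the enolate by a tethered methyl ketone. It forms two C–C bonds, the ring and all three stereocentres. The precursor is the MOM-protected (E)-aroyl enone of a benzoylphloroglucinol with a 6-oxo chain. Deoxygenation, deprotection and dearomatising gem-diprenylation follow.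

Key step: step 6

Remark: the facial sense of BINAP–rhodium additions to (E)-configured acyclic acceptors is assumed to carry over to enone 10, which calls for (R)-BINAP to obtain the (5S) centre.

Step 1
Reactants: 1 2,4,6-trihydroxybenzophenone; 2 acetic anhydride
Product: 3 3-acetyl-2,4,6-trihydroxybenzophenone
Conditions: Ac2O (1.1 equiv), MeSO3H, 80 °C; H2O quench
Reagents that add atoms: acetic anhydride (2), CC(=O)OC(C)=O
Why: Friedel–Crafts C-acylation: the ring of 1 is still strongly activated by three hydroxyl groups and offers two equivalent free carbons, while the product, now carrying two acyl groups, is deactivated towards a third acylation.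

Step 2
Reactants: 3 3-acetyl-2,4,6-trihydroxybenzophenone
Product: 4 1-[3-benzoyl-2,4,6-tris(methoxymethoxy)phenyl]ethan-1-one
Conditions: NaH (3.5 equiv), MOMCl (4 equiv), DMF, 0 °C → rt
Reagents that add atoms: chloromethyl methyl ether (MOMCl), COCCl
Why: Williamson etherification of the phenoxides with the hard, very reactive MOMCl should go to completion even at the hydrogen-bonded positions, and the phenols (far more acidic than the methyl ketone) consume the hydride before any enolate can form.

Step 3
Reactants: 5 6-methylhept-5-en-2-one
Product: 7 4-oxopentanal, via secondary ozonide 6 (not isolated)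
Conditions: O3, CH2Cl2, −78 °C; then Me2S, −78 °C → rt
Reagents that add atoms: ozone, [O-][O+]=O
Why: Ozonolysis with reductive work-up cleaves the electron-rich trisubstituted alkene and leaves the ketone untouched; the aldehyde is used directly after removal of acetone.

Step 4
Reactants: 4 1-[3-benzoyl-2,4,6-tris(methoxymethoxy)phenyl]ethan-1-one; 7 4-oxopentanal
Product: 8 rac-1-[3-benzoyl-2,4,6-tris(methoxymethoxy)phenyl]-3-hydroxyheptane-1,6-dione
Conditions: LiHMDS (1.05 equiv), THF, −78 °C; then 7 (1.3 equiv), −78 °C; aq. NH4Cl
Reagents that add atoms: 4-oxopentanal (7), CC(=O)CCC=O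
Why: Directed (crossed) aldol addition: 4 has a single enolisable position, and its preformed lithium enolate should attack the aldehyde of 7 much faster than the ketone carbonyl or an acidic proton at −78 °C; the new carbinol centre is racemic and is removed in step 5.

Step 5
Reactants: 8 rac-1-[3-benzoyl-2,4,6-tris(methoxymethoxy)phenyl]-3-hydroxyheptane-1,6-dione
Product: 10 (E)-1-[3-benzoyl-2,4,6-tris(methoxymethoxy)phenyl]hept-2-ene-1,6-dione, via β-mesylate 9 (not isolated)
Conditions: MsCl, Et3N, CH2Cl2, 0 °C → rt
Reagents that add atoms: none
Why: Mesylation followed by E1cB elimination of the β-mesyloxy ketone gives the conjugated enone, for which the (E) geometry is strongly preferred; the MOM ethers and the other two ketones are inert to MsCl/Et3N.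

Step 6
Reactants: 10 (E)-1-[3-benzoyl-2,4,6-tris(methoxymethoxy)phenyl]hept-2-ene-1,6-dione; 11 isopropenylboronic acid pinacol ester
Product: 13 [3-benzoyl-2,4,6-tris(methoxymethoxy)phenyl][(1R,2S,5S)-2-hydroxy-2-methyl-5-(prop-1-en-2-yl)cyclopentyl]methanone, via rhodium(I) (Z)-enolate 12 (not isolated)
Conditions: [Rh(cod)OH]2 (2.5 mol %), (R)-BINAP (6 mol %), 11 (3 equiv), KOH (0.2 equiv), dioxane/H2O 10:1, 80 °C
Reagents that add atoms: isopropenylboronic acid pinacol ester (11), C=C(C)B1OC(C)(C)C(C)(C)O1
Why: Hydroxorhodium(I)–(R)-BINAP transmetalates with the hydroxide-activated boronate 11, the isopropenyl–rhodium species inserts the enone C2=C3 bond on the ligand-controlled face to give the oxa-π-allyl (Z)-enolate 12, this adds to the C6 methyl ketone before water can protonate it, and hydrolysis of the rhodium aldolate returns Rh–OH. The closest known reaction type is the rhodium-catalysed enantioselective conjugate addition–aldol cyclisation of enone-ketones with organoboron reagents, together with the established use of alkenylboron donors in rhodium 1,4-additions. The cyclopentane closes by a 5-exo-trig, enolexo aldol addition (C2–C6 bond) through a chair-like, rhodium-bridged transition state. The isopropenyl-bearing centre (5S) is set by the ligand; the acyl-bearing ring carbon (1R) by allylic strain in the (Z)-enolate, which puts isopropenyl and the forming bond on opposite faces (trans); and the carbinol centre (2S) by the closed transition state, which holds both oxygens on rhodium and so places OH cis to the aroyl group. The step needs 1,4- over 1,2-addition and aldol capture over protonation or base-induced Michael closure; these are secured by the twisted but still conjugated enone, the unhindered methyl ketone on a five-ring tether, the non-enolisable and shielded benzophenone carbonyl, and MOM protection of both ortho phenols (no oxa-Michael closure to a chromanone).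

Step 7
Reactants: 13 [3-benzoyl-2,4,6-tris(methoxymethoxy)phenyl][(1R,2S,5S)-2-hydroxy-2-methyl-5-(prop-1-en-2-yl)cyclopentyl]methanone
Product: 14 [3-{hydroxy[(1S,2S,5S)-2-hydroxy-2-methyl-5-(prop-1-en-2-yl)cyclopentyl]methyl}-2,4,6-tris(methoxymethoxy)phenyl](phenyl)methanone (ring centres spatially as in 13; the 1S descriptor reflects only a CIP priority change; carbinol configuration not assigned)
Conditions: Me4NBH(OAc)3 (5 equiv), MeCN/AcOH 1:1, −20 °C → rt
Reagents that add atoms: none
Why: Saksena–Evans hydroxyl-directed reduction: the tertiary alcohol exchanges onto boron and delivers hydride intramolecularly to the neighbouring aryl ketone through a six-membered transition state, whereas the benzophenone carbonyl has no directing hydroxyl and is not reduced by triacetoxyborohydride; the new carbinol centre is immaterial because it is erased in step 8.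

Step 8
Reactants: 14 the benzylic carbinol
Product: 15 [3-{[(1R,2S,5S)-2-hydroxy-2-methyl-5-(prop-1-en-2-yl)cyclopentyl]methyl}-2,4,6-tris(methoxymethoxy)phenyl](phenyl)methanone
Conditions: Et3SiH (5 equiv), TFA (5 equiv), CH2Cl2, −40 °C
Reagents that add atoms: none
Why: Ionic hydrogenation: the carbinol, flanked by a 2,4,6-trioxygenated arene, should ionise with a few equivalents of TFA at −40 °C, where the tertiary alcohol, the isopropenyl group, the MOM ethers and the twisted diaryl ketone do not react, and excess silane reduces the cation to the methylene link without touching the adjacent stereocentre.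

Step 9
Reactants: 15 the tris-MOM methylene compound
Product: 16 [2,4,6-trihydroxy-3-{[(1R,2S,5S)-2-hydroxy-2-methyl-5-(prop-1-en-2-yl)cyclopentyl]methyl}phenyl](phenyl)methanone
Conditions: ZnBr2 (3.5 equiv), n-PrSH (7 equiv), CH2Cl2, 0 °C → rt
Reagents that add atoms: none
Why: Lewis acid/thiol cleavage of the MOM acetals is fast under non-protic conditions that should spare the tertiary alcohol and the isopropenyl group, and the thiol captures the methoxymethyl cation so that the nucleophilic free ring carbon is not alkylated.

Step 10
Reactants: 16 the triphenol; 17 prenyl bromide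
Product: 19 hypercalin B, via monoprenyl triphenol 18 (not isolated)
Conditions: NaOMe (3 equiv), MeOH, 0 °C; 17 (2.2 equiv), 0 °C → rt; aq. HCl to pH 3
Reagents that add atoms: prenyl bromide (17), CC(C)=CCBr
Why: Dearomatising C-alkylation of an acylphloroglucinol, the reaction used for lupulone-type β-acids: the phenoxide is prenylated first at its only unsubstituted ring carbon (18), and the anion of 18 is alkylated again at that same carbon, which is less hindered than the carbon carrying the branched cyclopentylmethyl group, with the protic solvent favouring C- over O-alkylation; no stereocentre is formed or touched.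

Compound list
1 | 2,4,6-trihydroxybenzophenone | O=C(c1ccccc1)c1c(O)cc(O)cc1O | starting material
2 | acetic anhydride | CC(=O)OC(C)=O | starting material
3 | 3-acetyl-2,4,6-trihydroxybenzophenone | CC(=O)c1c(O)cc(O)c(C(=O)c2ccccc2)c1O | intermediate
4 | 1-[3-benzoyl-2,4,6-tris(methoxymethoxy)phenyl]ethan-1-one | CC(=O)c1c(OCOC)cc(OCOC)c(C(=O)c2ccccc2)c1OCOC | intermediate
5 | 6-methylhept-5-en-2-one | CC(=O)CCC=C(C)C | starting material
6 | secondary ozonide, 4-(5,5-dimethyl-1,2,4-trioxolan-3-yl)butan-2-one (not isolated) | CC(=O)CCC1OOC(C)(C)O1 | intermediate
7 | 4-oxopentanal | CC(=O)CCC=O | intermediate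
8 | rac-1-[3-benzoyl-2,4,6-tris(methoxymethoxy)phenyl]-3-hydroxyheptane-1,6-dione | CC(=O)CCC(O)CC(=O)c1c(OCOC)cc(OCOC)c(C(=O)c2ccccc2)c1OCOC | intermediate
9 | 3-O-methanesulfonate of 8 (not isolated) | CC(=O)CCC(OS(C)(=O)=O)CC(=O)c1c(OCOC)cc(OCOC)c(C(=O)c2ccccc2)c1OCOC | intermediate
10 | (E)-1-[3-benzoyl-2,4,6-tris(methoxymethoxy)phenyl]hept-2-ene-1,6-dione | CC(=O)CC/C=C/C(=O)c1c(OCOC)cc(OCOC)c(C(=O)c2ccccc2)c1OCOC | intermediate
11 | isopropenylboronic acid pinacol ester | C=C(C)B1OC(C)(C)C(C)(C)O1 | starting material
12 | rhodium(I) (Z)-enolate of the 1,4-adduct, S at the isopropenyl-bearing carbon, (R)-BINAP on rhodium not drawn (not isolated) | CC(=O)CC[C@H](C(C)=C)/C=C(\O[Rh])c1c(OCOC)cc(OCOC)c(C(=O)c2ccccc2)c1OCOC | intermediate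
13 | [3-benzoyl-2,4,6-tris(methoxymethoxy)phenyl][(1R,2S,5S)-2-hydroxy-2-methyl-5-(prop-1-en-2-yl)cyclopentyl]methanone (OH cis, isopropenyl trans to the aroyl group) | C=C(C)[C@H]1CC[C@](C)(O)[C@@H]1C(=O)c1c(OCOC)cc(OCOC)c(C(=O)c2ccccc2)c1OCOC | intermediate
14 | benzylic carbinol from 13, cyclopentane centres (1S,2S,5S) by CIP and spatially unchanged, carbinol carbon unassigned | C=C(C)[C@H]1CC[C@](C)(O)[C@@H]1C(O)c1c(OCOC)cc(OCOC)c(C(=O)c2ccccc2)c1OCOC | intermediate
15 | [3-{[(1R,2S,5S)-2-hydroxy-2-methyl-5-(prop-1-en-2-yl)cyclopentyl]methyl}-2,4,6-tris(methoxymethoxy)phenyl](phenyl)methanone | C=C(C)[C@H]1CC[C@](C)(O)[C@@H]1Cc1c(OCOC)cc(OCOC)c(C(=O)c2ccccc2)c1OCOC | intermediate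
16 | [2,4,6-trihydroxy-3-{[(1R,2S,5S)-2-hydroxy-2-methyl-5-(prop-1-en-2-yl)cyclopentyl]methyl}phenyl](phenyl)methanone | C=C(C)[C@H]1CC[C@](C)(O)[C@@H]1Cc1c(O)cc(O)c(C(=O)c2ccccc2)c1O | intermediate
17 | prenyl bromide (1-bromo-3-methylbut-2-ene) | CC(C)=CCBr | starting material
18 | 5-prenyl derivative of 16, fully substituted aromatic triphenol (not isolated) | C=C(C)[C@H]1CC[C@](C)(O)[C@@H]1Cc1c(O)c(CC=C(C)C)c(O)c(C(=O)c2ccccc2)c1O | intermediate
19 | hypercalin B, cyclopentane centres (1R,2S,5S) | C=C(C)[C@H]1CC[C@](C)(O)[C@@H]1CC1=C(O)C(CC=C(C)C)(CC=C(C)C)C(=O)C(C(=O)c2ccccc2)=C1O | target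

Total step count: 10. Longest linear sequence: 9 steps (1 → 3 → 4 → 8 → 10 → 13 → 14 → 15 → 16 → 19; step 3 is a one-step side branch).

Steps most likely to fail

Step 6. The rhodium enolate may be protonated before it reaches the methyl ketone, the base may close 10 by an intramolecular Michael addition, or facial discrimination may be poor with the small isopropenyl group on this di-ortho-substituted aryl enone. The fallback separates the two bond formations. It sets out from 10: a rhodium-catalysed asymmetric 1,4-addition alone (potassium isopropenyltrifluoroborate, BINAP– or chiral diene–rhodium, protic medium at lower temperature, so that the enolate is simply protonated) should give the open diketone (S)-1-[3-benzoyl-2,4,6-tris(methoxymethoxy)phenyl]-3-(prop-1-en-2-yl)heptane-1,6-dione F1. The ring is then closed in a separate, reversible intramolecular aldol addition (catalytic KOt-Bu, t-BuOH/THF, 0 °C). Only the aryl-ketone α-carbon can reach the methyl ketone through an unstrained five-membered ring, and equilibration should favour isopropenyl and methyl trans to the aroyl group (OH cis, hydrogen-bonded). The fallback comes back to the route at 13.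

Step 10. The second alkylation may go to the ring carbon that carries the cyclopentylmethyl group, and O-alkylation or a third alkylation may compete. The fallback sets out from 16, which is treated with one equivalent of 17 under the same base so that the monoprenyl triphenol 18 is isolated. The second prenyl group is then delivered by a palladium-catalysed Tsuji–Trost allylation (Pd(PPh3)4, tert-butyl 3-methylbut-2-en-1-yl carbonate, THF, rt). The soft, bulky π-prenyl palladium electrophile should react at carbon, at the less hindered prenyl-bearing ring position and through its unsubstituted terminus. The fallback comes back at 19 and makes no compound outside the list (F0).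

Step 8. The benzylic cation may fragment (Grob/retro-Prins cleavage of the C1–C2 bond of the cyclopentane, driven by the β-hydroxyl), may be trapped by an ortho MOM oxygen, or the acid may reach the tertiary alcohol and the isopropenyl group before hydride transfer. The fallback replaces the cation by a radical and sets out from 14. The 1,3-diol is closed to the cyclic thionocarbonate F2 (1,1′-thiocarbonyldiimidazole, DMAP, toluene, 80 °C). Bu3SnH/AIBN (toluene, 80 °C) then cleaves the benzylic C–O bond selectively, since this gives the more stabilised radical, and leaves the tertiary oxygen as the S-tributylstannyl thiocarbonate F3 (Barton–McCombie deoxygenation of a diol thionocarbonate). K2CO3/MeOH hydrolyses F3, and the fallback comes back to the route at 15.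

Further compounds
F1 | step 6 | (S)-1-[3-benzoyl-2,4,6-tris(methoxymethoxy)phenyl]-3-(prop-1-en-2-yl)heptane-1,6-dione | CC(=O)CC[C@H](C(C)=C)CC(=O)c1c(OCOC)cc(OCOC)c(C(=O)c2ccccc2)c1OCOC
F2 | step 8 | cyclic thionocarbonate of diol 14 (1,3-dioxane-2-thione fused to the cyclopentane) | C=C(C)[C@H]1CC[C@]2(C)OC(=S)OC(c3c(OCOC)cc(OCOC)c(C(=O)c4ccccc4)c3OCOC)[C@H]12
F3 | step 8 | S-tributylstannyl thiocarbonate of 15 at the tertiary oxygen | C=C(C)[C@H]1CC[C@](C)(OC(=O)S[Sn](CCCC)(CCCC)CCCC)[C@@H]1Cc1c(OCOC)cc(OCOC)c(C(=O)c2ccccc2)c1OCOC
F0 | step 10 | none | none
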